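1. I had 3 questions to answer about birch, which gets its substrate in portions, and alder, which gets it all at the start. Both flasks have the same charges.

| setting | Sunday's | Wednesday's | birch | alder |
|---|---|---|---|---|
| substrate | 10 mM (in portions, 3) | 10 mM (in portions, 3) | 10 mM (in portions, 3) | 10 mM |
| reagent | 15 mM | 22 mM | 30.0 mM | 30.0 mM |
| remark | run made earlier; portions every 25 min | run made earlier; portions every 25 min | the portions of substrate follow each other after 25 min, the first at the start | everything together at the start |
| time |  |  | 80 min | 250 min |

| run | time / min | first product / % |
|---|---|---|
| Sunday's | 20.0 | 8.5 |
| Sunday's | 40.0 | 19.0 |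
| Sunday's | 60.0 | 23.8 |
| Sunday's | 80.0 | 31.6 |
| Sunday's | 90.0 | 32.4 |
| Wednesday's | 8.00 | 5.4 |
| Wednesday's | 15.0 | 7.3 |
| Wednesday's | 25.0 | 11.3 |
| Wednesday's | 50.0 | 21.9 |
| Wednesday's | 90.0 | 35.5 |

(scatter of a reading: 1 percentage point)

- the earlier runs were read with a standard deviation of 1 percentage point
- a reading or a percentage of first product counts all its forms, free or not

1. which one finishes higher in amount of first product, in percent of the substrate charged ("neither" within 2 percentage points) (birch / alder / neither)
2. amount of first product at the end, in percent of the substrate charged, birch
3. amount of first product at the end, in percent of the substrate charged, alder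

2. The earlier runs looked contradictory. Wednesday's run had 1.47 times the reagent of Sunday's, yet first product rose by 0.00385 /min of the charge in Sunday's run and 0.00372 /min in Wednesday's. These are readings, and their ratio is 0.966.

3. I cleared this up by holding the slopes against the scatter. Each slope rests on two readings, Sunday's at 20.0 min and 80.0 min, Wednesday's at 25.0 min and 90.0 min. Across Sunday's 60.0 min the two slopes part by 0.76 percentage points, less than the scatter of one reading, 1 point. So these windows did not tell the two reagent charges apart. I call the mean of the two slopes, 0.00379 /min, the fed rise: the gain of first product per minute, all forms counted, as a share of the charge, over these windows. Both windows reach past the last portion, which went in at 50.0 min.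

4. For birch, my reckoning was the fed rise times the time, 30.3 %. Alder has no feed, so the fed rise gave me no number for it.

5. The forecast said birch, with birch at 33 % (27 % to 39 %), which is more than my figure, and alder at 9 % (4 % to 20 %). From the first portion it read “the rate rises with reagent, roughly first order within the noise”, whereas my later slopes did not separate the two runs.

6. The flasks gave birch: birch 33.0 %, and alder 23.9 %, which is higher than the top of the forecast's range.

    substrate + reagent → first product (k = 1.80 /M/min)
    substrate + reagent → other mono adduct (k = 2.30 /M/min)
    reagent + first product → double product (k = 1.60 /M/min)
    reagent + other mono adduct → double product (k = 0.220 /M/min)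
    crystals ⇌ first product, rate k5*(cs5 - [first product]) while solid is left; crystals form when [first product] > cs5 (solubility = 0.270 mM, k = 0.760 /min)

Birch had 3.09 % substrate standing just before its last portion at 50.0 min, and its first product reached 33.0 % of the substrate charged, with crystals at 30.2 % of the substrate charged, a mean rise of 0.00412 /min against the fed rise of 0.00379 /min. Alder had 0.00588 % substrate left at 125 min, and from then to 250 min, with reagent down to 48.9 % of its charge, its first product fell from 32.1 % to 23.9 %, a mean fall of 6.54 × 10⁻⁴ /min against the fed rise of 0.00379 /min.

(Readings and results stem from a simulated flask on assumed constants; the scatter is artificial.)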